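(The data were generated by integration for substances that don't exist; the scatter is artificial.)

Time came first: I asked whether the 30 min allowed to this flask mattered at all.

- dawn: starting material 0.019 M; first nucleophile 1.5 equiv; second nucleophile 1.2 equiv; protic impurity 2.6 mM; run made earlier
- flask: starting material 0.013 M; first nucleophile 1.50 equiv; second nucleophile 1.20 equiv; protic impurity 2.60 mM; time 30 min

dawn run (percent of the starting material charged)

| time / min | starting material / % | target / % | solvolysis product / % | other capture product / % |
|---|---|---|---|---|
| 0.167 | 31.5 | 24.5 | 25.9 | 11.0 |
| 0.500 | 4.0 | 36.0 | 36.5 | 13.3 |
| 0.833 | 0.3 | 36.9 | 40.5 | 12.2 |
| 1.33 | 0.3 | 36.8 | 39.0 | 13.4 |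
| 2.00 | 0 | 36.8 | 40.0 | 12.6 |
| 2.50 | 0 | 37.7 | 38.5 | 13.0 |
| 3.00 | 0.7 | 37.9 | 39.8 | 13.1 |

(readings scatter by 0.5 percentage points)

- on the list of suspects stand: starting material -> intermediate; first nucleophile + intermediate -> target; second nucleophile + intermediate -> other capture product; intermediate -> solvolysis product; starting material + protic impurity -> quenched substrate; 2 second nucleophile -> homo dimer
- the reaction counts as stopped when no species that holds the starting material changes by six tenths of a point or more over the second half of the time

* at 30 min, what has stopped the reaction, if anything has (the first nucleophile has run out first / it is still moving / all of the starting material has reacted)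
* part of the starting material gone at 30 min
* the target standing at 30 min, as a percentage of the starting material charged
* the solvolysis product standing at 30 min, as a percentage of the starting material charged
* the other capture product standing at 30 min, as a percentage of the starting material charged

In the dawn run, starting material stood at 31.5% after 0.167 min, which reads as a half-life of 0.100 min. Both suspected exits of starting material are first order in it and the protic impurity was charged alike, so I carried that half-life over; it is far shorter than the time allowed, so I expected the flask to have consumed its starting material.

The next question was the fate of one molecule at the intermediate. There it can meet the first nucleophile, a pseudo-first-order capture that scales with c(first nucleophile), meet the second nucleophile, or undergo solvolysis, which does not depend on c(first nucleophile). The latest dawn reading gave target over solvolysis product as 0.952. The average c(first nucleophile), its charge less half the target made, was 24.9 mM. Dividing gave a reading of S = 38.2 M⁻¹, the selectivity factor: target formed per solvolysis product, per unit of average c(first nucleophile).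

What odds did the flask offer? Spending dawn's percentage of target as a first guess, I reckoned 0.652 for the flask, lower than dawn's ratio.

The forecast said: all of the starting material has reacted, with 100% gone, target 30.4%, solvolysis product 45.8% and other capture product 11.5%, adding that the “first nucleophile stays in excess”. Its ratio, 0.664, stood slightly above mine.

The flask gave: all of the starting material has reacted, with 100% gone, target 30.6%, solvolysis product 46.1% and other capture product 11.7%.

    starting material → intermediate (k = 0.100 s⁻¹)
    first nucleophile + intermediate → target (k = 160 M⁻¹ s⁻¹)
    second nucleophile + intermediate → other capture product (k = 100 M⁻¹ s⁻¹)
    intermediate → solvolysis product (k = 4.20 s⁻¹)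
    starting material + protic impurity → quenched substrate (k = 7.60 M⁻¹ s⁻¹)
    2 second nucleophile → homo dimer (k = 1.70 M⁻¹ s⁻¹)

At the flask's charge, the first nucleophile captured the intermediate at 3.12 s⁻¹, slower than solvolysis at 4.2 s⁻¹. The flask's ratio stood at 0.664, and S with the target actually formed gives 0.670. A neighbouring flask charged with 0.0032 M of starting material, at the same equivalents, held target 11.9% and solvolysis product 67.5%, a ratio of 0.176, and S gives 0.176.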